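## Retrosynthetic overview

1. Target 29 ⇐ diacetylation of lactone triol 28 ⇐ transannular 7-exo opening (inversion at C12) of the (11S,12S)-epoxide by the C16 acid, itself made by allylic oxidation of the isopropenyl group.
2. Epoxide ⇐ (E)-C11=C12 macrocycle 22 ⇐ retro-ene transposition of the allylic alcohol from a CrCl2/NiCl2 ring closure (C11–C12 bond, 14-membered carbocycle).
3. Oxolane ring ⇐ osmium-oxo [3+2] cycloaddition of the 7,8-diol onto the (E)-C3=C4 alkene (sets C4 and C3); C7 ⇐ chelation-controlled reduction next to C8.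
4. C5–C6 bond and (E)-C3=C4 ⇐ ester methylenation then Claisen [3,3] rearrangement of an allylic ester built from a limonene-derived alcohol and a linalool-derived acid.
5. Ring order: oxolane (step 10), 14-membered carbocycle (step 13), epoxide (step 15), seven-membered lactone (step 18); C1 comes from (R)-limonene, C8 from (R)-linalool.

Assumption: names use cembrane numbering (ring C1–C14; C15 with C16 and C17 on C1; methyls C18, C19, C20 on C4, C8, C12; "11,12-seco" means the C11–C12 bond is not yet formed).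

## Route

Step 1
Reactants: 1 (R)-(+)-limonene
Product: 2 (3R)-6-oxo-3-(prop-1-en-2-yl)heptanal
Conditions: O3 (1.0 equiv), CH2Cl2/MeOH, −78 °C; Me2S, −78 → 23 °C
Reagents that add atoms: ozone ([O-][O+]=O)
Why: Chemoselective ozonolysis cleaves the electron-rich trisubstituted ring alkene and leaves the 1,1-disubstituted isopropenyl group, so the C1 stereocentre is carried over untouched from limonene.

Step 2
Reactants: 2 (3R)-6-oxo-3-(prop-1-en-2-yl)heptanal
Product: 3 (5R,7RS)-7-hydroxy-8-methyl-5-(prop-1-en-2-yl)non-8-en-2-one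
Conditions: CH2=C(CH3)MgBr (1.05 equiv), THF, −78 °C
Reagents that add atoms: isopropenylmagnesium bromide (CC(=C)[Mg]Br)
Why: Grignard addition at −78 °C is selective for the aldehyde over the methyl ketone; the new carbinol centre (C3) is formed as both epimers and is destroyed in step 8.

Step 3
Reactants: 4 (R)-(−)-linalool
Product: 6 (4R)-4-methylhex-5-ene-1,4-diol, via lactol 5 (not isolated)
Conditions: O3 (1.0 equiv), CH2Cl2/MeOH, −78 °C; NaBH4, −78 → 0 °C
Reagents that add atoms: ozone ([O-][O+]=O)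
Why: Ozonolysis picks the trisubstituted alkene over the vinyl group and the reductive work-up gives the primary alcohol, with the tertiary carbinol (future C8) bought from linalool.

Step 4
Reactants: 6 (4R)-4-methylhex-5-ene-1,4-diol
Product: 7 (3R)-3-methyl-3,6-bis(triethylsilyloxy)hex-1-ene
Conditions: Et3SiOTf (2.4 equiv), 2,6-lutidine, CH2Cl2, −78 → 0 °C
Reagents that add atoms: triethylsilyl trifluoromethanesulfonate (CC[Si](CC)(CC)OS(=O)(=O)C(F)(F)F)
Why: Silyl triflate silylation protects both the primary and the hindered tertiary hydroxyl so that no free OH interferes with steps 5 to 8.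

Step 5
Reactants: 7 (3R)-3-methyl-3,6-bis(triethylsilyloxy)hex-1-ene
Product: 9 (2R)-2-methyl-2,5-bis(triethylsilyloxy)pentanoic acid, via aldehyde 8 (not isolated)
Conditions: O3, CH2Cl2, −78 °C; PPh3; then NaClO2, NaH2PO4, 2-methylbut-2-ene, t-BuOH/H2O, 0 → 23 °C
Reagents that add atoms: ozone ([O-][O+]=O); sodium chlorite ([Na+].[O-]Cl=O)
Why: Ozonolysis of the only remaining alkene followed by Pinnick oxidation turns the vinyl group into the C7 carboxylic acid without touching the quaternary stereocentre.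

Step 6
Reactants: 3 (5R,7RS)-7-hydroxy-8-methyl-5-(prop-1-en-2-yl)non-8-en-2-one; 9 (2R)-2-methyl-2,5-bis(triethylsilyloxy)pentanoic acid
Product: 10 (5R)-2-methyl-8-oxo-5-(prop-1-en-2-yl)non-1-en-3-yl (2R)-2-methyl-2,5-bis(triethylsilyloxy)pentanoate
Conditions: 2,4,6-Cl3C6H2COCl, Et3N, THF, 23 °C; then 3, DMAP, toluene, 40 °C
Reagents that add atoms: none
Why: Yamaguchi esterification via the mixed anhydride joins the hindered α-quaternary acid to the secondary allylic alcohol and so links the two chiral-pool fragments.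

Step 7
Reactants: 10 (5R)-2-methyl-8-oxo-5-(prop-1-en-2-yl)non-1-en-3-yl (2R)-2-methyl-2,5-bis(triethylsilyloxy)pentanoate
Product: 11 (5R)-2-methyl-5-(prop-1-en-2-yl)-8-(trifluoromethanesulfonyloxy)nona-1,8-dien-3-yl (2R)-2-methyl-2,5-bis(triethylsilyloxy)pentanoate
Conditions: LDA (1.1 equiv), THF, −78 °C; PhNTf2, −78 → 0 °C
Reagents that add atoms: N-phenylbis(trifluoromethanesulfonimide) (O=S(=O)(N(c1ccccc1)S(=O)(=O)C(F)(F)F)C(F)(F)F)
Why: Kinetic deprotonation of the methyl ketone on its methyl side and O-triflation give the terminal enol triflate (the ester has no α-hydrogen), which masks C12 through step 8 and is the coupling handle for step 13.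

Step 8
Reactants: 11 (5R)-2-methyl-5-(prop-1-en-2-yl)-8-(trifluoromethanesulfonyloxy)nona-1,8-dien-3-yl (2R)-2-methyl-2,5-bis(triethylsilyloxy)pentanoate
Product: 13 (1R,3E,8R)-8,11-bis(triethylsilyloxy)-12-(trifluoromethanesulfonyloxy)-11,12-secocembra-3,12(20),15(17)-trien-7-one, via enol ether 12 (not isolated)
Conditions: Cp2TiMe2 (3 equiv), toluene, 70 °C (dark); then 110 °C
Reagents that add atoms: dimethyltitanocene (C[Ti](C)(C1C=CC=C1)C1C=CC=C1)
Why: Petasis methylenation turns the ester into an allyl vinyl ether whose Claisen [3,3] rearrangement through a chair with the C2 chain equatorial forms the C5–C6 bond, the (E)-C3=C4 alkene and the C7 ketone.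

Step 9
Reactants: 13 (1R,3E,8R)-8,11-bis(triethylsilyloxy)-12-(trifluoromethanesulfonyloxy)-11,12-secocembra-3,12(20),15(17)-trien-7-one
Product: 15 (1R,3E,7S,8R)-12-(trifluoromethanesulfonyloxy)-11,12-secocembra-3,12(20),15(17)-triene-7,8,11-triol, via hydroxy ketone 14 (not isolated)
Conditions: HF·pyridine, THF, 0 °C; then Zn(BH4)2, Et2O, −20 °C
Reagents that add atoms: none
Why: After desilylation, Cram-chelate reduction (zinc bridging the C7 carbonyl and the C8 hydroxyl, hydride from the methyl face) gives the anti 7,8-diol, so C7 (S) is set by the linalool-derived C8.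

Step 10
Reactants: 15 (1R,3E,7S,8R)-12-(trifluoromethanesulfonyloxy)-11,12-secocembra-3,12(20),15(17)-triene-7,8,11-triol
Product: 16 (1R,3R,4R,7S,8R)-4,7-epoxy-12-(trifluoromethanesulfonyloxy)-11,12-secocembra-12(20),15(17)-diene-3,8,11-triol
Conditions: K2OsO2(OH)4 (5 mol %), pyridine N-oxide (2 equiv), citric acid, Cu(OTf)2 (cat.), MeCN/pH 6.5 buffer, 60 °C
Reagents that add atoms: pyridine N-oxide ([O-][n+]1ccccc1)
Why: The hexavalent osmium glycolate of the 7,8-diol adds across the (E)-C3=C4 alkene in an intramolecular metal-oxo [3+2] cycloaddition (Donohoe oxidative cyclisation); this closes the 2,5-cis oxolane and, by syn addition, sets C4 (R) and C3 (R) from C7, while the isopropenyl and enol triflate alkenes are out of reach.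

Step 11
Reactants: 16 (1R,3R,4R,7S,8R)-4,7-epoxy-12-(trifluoromethanesulfonyloxy)-11,12-secocembra-12(20),15(17)-diene-3,8,11-triol
Product: 17 (1R,3R,4R,7S,8R)-4,7-epoxy-3,8,11-tris(triethylsilyloxy)-11,12-secocembra-12(20),15(17)-dien-12-yl trifluoromethanesulfonate
Conditions: Et3SiOTf (3.5 equiv), 2,6-lutidine, CH2Cl2, −78 → 0 °C
Reagents that add atoms: triethylsilyl trifluoromethanesulfonate (CC[Si](CC)(CC)OS(=O)(=O)C(F)(F)F)
Why: Exhaustive silylation blocks the C8 hydroxyl (which would otherwise form a lactol with the C11 aldehyde and later attack the 11,12-epoxide) and the C3 hydroxyl.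

Step 12
Reactants: 17 (1R,3R,4R,7S,8R)-4,7-epoxy-3,8,11-tris(triethylsilyloxy)-11,12-secocembra-12(20),15(17)-dien-12-yl trifluoromethanesulfonate
Product: 18 (1R,3R,4R,7S,8R)-4,7-epoxy-3,8-bis(triethylsilyloxy)-12-(trifluoromethanesulfonyloxy)-11,12-secocembra-12(20),15(17)-dien-11-al
Conditions: (COCl)2, DMSO, CH2Cl2, −78 → −30 °C; Et3N
Reagents that add atoms: none
Why: Under Swern conditions a primary triethylsilyl ether is cleaved and oxidised directly to the aldehyde while secondary and tertiary silyl ethers survive.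

Step 13
Reactants: 18 (1R,3R,4R,7S,8R)-4,7-epoxy-3,8-bis(triethylsilyloxy)-12-(trifluoromethanesulfonyloxy)-11,12-secocembra-12(20),15(17)-dien-11-al
Product: 19 (1R,3R,4R,7S,8R,11RS)-4,7-epoxy-3,8-bis(triethylsilyloxy)cembra-12(20),15(17)-dien-11-ol
Conditions: CrCl2 (12 equiv), NiCl2 (0.2 equiv), DMF/THF, 23 °C, 2 mM
Reagents that add atoms: none
Why: Intramolecular Nozaki–Hiyama–Kishi coupling of the enol triflate with the aldehyde closes the 14-membered carbocycle at C11–C12; the C11 carbinol configuration does not matter because it is erased in step 14.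

Step 14
Reactants: 19 (1R,3R,4R,7S,8R,11RS)-4,7-epoxy-3,8-bis(triethylsilyloxy)cembra-12(20),15(17)-dien-11-ol
Product: 22 (1R,3R,4R,7S,8R,11E)-4,7-epoxy-3,8-bis(triethylsilyloxy)cembra-11,15(17)-diene, via sulfonylhydrazine 20 (not isolated), via allylic diazene 21 (not isolated)
Conditions: 2-NO2C6H4SO2NHNH2, PPh3, DEAD, N-methylmorpholine, THF, −30 → 23 °C
Reagents that add atoms: none
Why: Myers reductive transposition (Mitsunobu displacement, sulfinate loss, then sigmatropic retro-ene loss of N2 from the allylic diazene) delivers hydrogen to the exocyclic methylene and should give the (E)-C11=C12 alkene, because C10 avoids the C13 substituent in the transition state.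

Step 15
Reactants: 22 (1R,3R,4R,7S,8R,11E)-4,7-epoxy-3,8-bis(triethylsilyloxy)cembra-11,15(17)-diene
Product: 23 (1R,3R,4R,7S,8R,11S,12S)-4,7:11,12-diepoxy-3,8-bis(triethylsilyloxy)cembr-15(17)-ene
Conditions: mCPBA (1.05 equiv), NaHCO3, CH2Cl2, −20 °C
Reagents that add atoms: 3-chloroperoxybenzoic acid (OOC(=O)c1cccc(Cl)c1)
Why: Prilezhaev epoxidation takes the trisubstituted alkene ahead of the isopropenyl group, and the face is set only by the conformation of the bridged macrocycle (peripheral attack); which face that is cannot be predicted with confidence, hence the fallback below.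

Step 16
Reactants: 23 (1R,3R,4R,7S,8R,11S,12S)-4,7:11,12-diepoxy-3,8-bis(triethylsilyloxy)cembr-15(17)-ene
Product: 24 (1R,3R,4R,7S,8R,11S,12S)-4,7:11,12-diepoxy-3,8-bis(triethylsilyloxy)cembr-15(17)-en-16-ol
Conditions: SeO2 (0.5 equiv), t-BuOOH (3 equiv), CH2Cl2, 23 °C
Reagents that add atoms: selenium dioxide (O=[Se]=O); tert-butyl hydroperoxide (CC(C)(C)OO)
Why: Riley allylic oxidation (ene reaction then [2,3]-sigmatropic shift) hydroxylates the methyl of the isopropenyl group, which is now the only alkene in the molecule.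

Step 17
Reactants: 24 (1R,3R,4R,7S,8R,11S,12S)-4,7:11,12-diepoxy-3,8-bis(triethylsilyloxy)cembr-15(17)-en-16-ol
Product: 26 (1R,3R,4R,7S,8R,11S,12S)-4,7:11,12-diepoxy-3,8-bis(triethylsilyloxy)cembr-15(17)-en-16-oic acid, via enal 25 (not isolated)
Conditions: TEMPO (0.2 equiv), PhI(OAc)2 (2.5 equiv), MeCN/pH 7 buffer, 23 °C
Reagents that add atoms: water (O)
Why: Oxoammonium oxidation in wet acetonitrile takes the primary allylic alcohol through the enal hydrate to the 2-substituted acrylic acid under near-neutral conditions that spare the epoxide and silyl ethers.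

Step 18
Reactants: 26 (1R,3R,4R,7S,8R,11S,12S)-4,7:11,12-diepoxy-3,8-bis(triethylsilyloxy)cembr-15(17)-en-16-oic acid
Product: 28 (1R,3R,4R,7S,8R,11S,12R)-4,7-epoxy-3,8,11-trihydroxycembr-15(17)-en-16,12-olide, via silyl lactone 27 (not isolated)
Conditions: CSA (0.3 equiv), CH2Cl2, 0 → 23 °C; then MeOH, 23 °C
Reagents that add atoms: none
Why: Acid-catalysed transannular 7-exo epoxide opening by the carboxylic acid at the tertiary C12 with inversion gives the α-methylene seven-membered lactone with C12 (R) and C11 (S), and methanolysis then removes both silyl groups.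

Step 19
Reactants: 28 (1R,3R,4R,7S,8R,11S,12R)-4,7-epoxy-3,8,11-trihydroxycembr-15(17)-en-16,12-olide
Product: 29 (1R,3R,4R,7S,8R,11S,12R)-3,11-diacetoxy-4,7-epoxy-8-hydroxycembr-15(17)-en-16,12-olide
Conditions: Ac2O (3 equiv), pyridine, DMAP (cat.), CH2Cl2, 0 → 23 °C
Reagents that add atoms: acetic anhydride (CC(=O)OC(C)=O)
Why: Acylation esterifies the two secondary hydroxyls (C3, C11) and leaves the hindered tertiary C8 hydroxyl free, giving the target.

## Compound list

1 | (R)-(+)-limonene, (4R)-1-methyl-4-(prop-1-en-2-yl)cyclohex-1-ene | CC1=CC[C@@H](CC1)C(C)=C | starting material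
2 | (3R)-6-oxo-3-(prop-1-en-2-yl)heptanal | O=CC[C@@H](CCC(C)=O)C(C)=C | intermediate
3 | (5R,7RS)-7-hydroxy-8-methyl-5-(prop-1-en-2-yl)non-8-en-2-one (carbinol epimers) | C=C(C)C(O)C[C@@H](CCC(C)=O)C(C)=C | intermediate
4 | (R)-(−)-linalool, (3R)-3,7-dimethylocta-1,6-dien-3-ol | C=C[C@](C)(O)CCC=C(C)C | starting material
5 | (5R)-5-ethenyl-5-methyloxolan-2-ol (lactol, anomers) | C=C[C@@]1(C)CCC(O)O1 | intermediate
6 | (4R)-4-methylhex-5-ene-1,4-diol | C=C[C@](C)(O)CCCO | intermediate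
7 | (3R)-3-methyl-3,6-bis(triethylsilyloxy)hex-1-ene | C=C[C@](C)(O[Si](CC)(CC)CC)CCCO[Si](CC)(CC)CC | intermediate
8 | (2R)-2-methyl-2,5-bis(triethylsilyloxy)pentanal | O=C[C@](C)(O[Si](CC)(CC)CC)CCCO[Si](CC)(CC)CC | intermediate
9 | (2R)-2-methyl-2,5-bis(triethylsilyloxy)pentanoic acid | OC(=O)[C@](C)(O[Si](CC)(CC)CC)CCCO[Si](CC)(CC)CC | intermediate
10 | (5R)-2-methyl-8-oxo-5-(prop-1-en-2-yl)non-1-en-3-yl (2R)-2-methyl-2,5-bis(triethylsilyloxy)pentanoate (epimers at the ester-bearing carbon) | C=C(C)C(OC(=O)[C@](C)(O[Si](CC)(CC)CC)CCCO[Si](CC)(CC)CC)C[C@@H](CCC(C)=O)C(C)=C | intermediate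
11 | (5R)-2-methyl-5-(prop-1-en-2-yl)-8-(trifluoromethanesulfonyloxy)nona-1,8-dien-3-yl (2R)-2-methyl-2,5-bis(triethylsilyloxy)pentanoate | C=C(C)C(OC(=O)[C@](C)(O[Si](CC)(CC)CC)CCCO[Si](CC)(CC)CC)C[C@@H](CCC(=C)OS(=O)(=O)C(F)(F)F)C(C)=C | intermediate
12 | allyl vinyl ether of 11 (ester C=O replaced by C=CH2) | C=C(C)C(OC(=C)[C@](C)(O[Si](CC)(CC)CC)CCCO[Si](CC)(CC)CC)C[C@@H](CCC(=C)OS(=O)(=O)C(F)(F)F)C(C)=C | intermediate
13 | (1R,3E,8R)-8,11-bis(triethylsilyloxy)-12-(trifluoromethanesulfonyloxy)-11,12-secocembra-3,12(20),15(17)-trien-7-one | CC[Si](CC)(CC)OCCC[C@@](C)(O[Si](CC)(CC)CC)C(=O)CC/C(C)=C/C[C@@H](CCC(=C)OS(=O)(=O)C(F)(F)F)C(C)=C | intermediate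
14 | (1R,3E,8R)-8,11-dihydroxy-12-(trifluoromethanesulfonyloxy)-11,12-secocembra-3,12(20),15(17)-trien-7-one | OCCC[C@@](C)(O)C(=O)CC/C(C)=C/C[C@@H](CCC(=C)OS(=O)(=O)C(F)(F)F)C(C)=C | intermediate
15 | (1R,3E,7S,8R)-12-(trifluoromethanesulfonyloxy)-11,12-secocembra-3,12(20),15(17)-triene-7,8,11-triol | OCCC[C@@](C)(O)[C@@H](O)CC/C(C)=C/C[C@@H](CCC(=C)OS(=O)(=O)C(F)(F)F)C(C)=C | intermediate
16 | (1R,3R,4R,7S,8R)-4,7-epoxy-12-(trifluoromethanesulfonyloxy)-11,12-secocembra-12(20),15(17)-diene-3,8,11-triol | OCCC[C@@](C)(O)[C@@H]1CC[C@@](C)(O1)[C@H](O)C[C@@H](CCC(=C)OS(=O)(=O)C(F)(F)F)C(C)=C | intermediate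
17 | (1R,3R,4R,7S,8R)-4,7-epoxy-3,8,11-tris(triethylsilyloxy)-11,12-secocembra-12(20),15(17)-dien-12-yl trifluoromethanesulfonate | CC[Si](CC)(CC)OCCC[C@@](C)(O[Si](CC)(CC)CC)[C@@H]1CC[C@@](C)(O1)[C@H](O[Si](CC)(CC)CC)C[C@@H](CCC(=C)OS(=O)(=O)C(F)(F)F)C(C)=C | intermediate
18 | (1R,3R,4R,7S,8R)-4,7-epoxy-3,8-bis(triethylsilyloxy)-12-(trifluoromethanesulfonyloxy)-11,12-secocembra-12(20),15(17)-dien-11-al | O=CCC[C@@](C)(O[Si](CC)(CC)CC)[C@@H]1CC[C@@](C)(O1)[C@H](O[Si](CC)(CC)CC)C[C@@H](CCC(=C)OS(=O)(=O)C(F)(F)F)C(C)=C | intermediate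
19 | (1R,3R,4R,7S,8R,11RS)-4,7-epoxy-3,8-bis(triethylsilyloxy)cembra-12(20),15(17)-dien-11-ol | OC1CC[C@@](C)(O[Si](CC)(CC)CC)[C@@H]2CC[C@@](C)(O2)[C@H](O[Si](CC)(CC)CC)C[C@@H](CCC1=C)C(C)=C | intermediate
20 | N-[(1R,3R,4R,7S,8R)-4,7-epoxy-3,8-bis(triethylsilyloxy)cembra-12(20),15(17)-dien-11-yl]-2-nitrobenzenesulfonohydrazide | NN(C1CC[C@@](C)(O[Si](CC)(CC)CC)[C@@H]2CC[C@@](C)(O2)[C@H](O[Si](CC)(CC)CC)C[C@@H](CCC1=C)C(C)=C)S(=O)(=O)c3ccccc3[N+]([O-])=O | intermediate
21 | (1R,3R,4R,7S,8R)-11-diazenyl-4,7-epoxy-3,8-bis(triethylsilyloxy)cembra-12(20),15(17)-diene | N=NC1CC[C@@](C)(O[Si](CC)(CC)CC)[C@@H]2CC[C@@](C)(O2)[C@H](O[Si](CC)(CC)CC)C[C@@H](CCC1=C)C(C)=C | intermediate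
22 | (1R,3R,4R,7S,8R,11E)-4,7-epoxy-3,8-bis(triethylsilyloxy)cembra-11,15(17)-diene | C/C1=C\CC[C@@](C)(O[Si](CC)(CC)CC)[C@@H]2CC[C@@](C)(O2)[C@H](O[Si](CC)(CC)CC)C[C@@H](CC1)C(C)=C | intermediate
23 | (1R,3R,4R,7S,8R,11S,12S)-4,7:11,12-diepoxy-3,8-bis(triethylsilyloxy)cembr-15(17)-ene | C[C@@]12O[C@H]1CC[C@@](C)(O[Si](CC)(CC)CC)[C@@H]3CC[C@@](C)(O3)[C@H](O[Si](CC)(CC)CC)C[C@@H](CC2)C(C)=C | intermediate
24 | (1R,3R,4R,7S,8R,11S,12S)-4,7:11,12-diepoxy-3,8-bis(triethylsilyloxy)cembr-15(17)-en-16-ol | C[C@@]12O[C@H]1CC[C@@](C)(O[Si](CC)(CC)CC)[C@@H]3CC[C@@](C)(O3)[C@H](O[Si](CC)(CC)CC)C[C@@H](CC2)C(CO)=C | intermediate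
25 | (1R,3R,4R,7S,8R,11S,12S)-4,7:11,12-diepoxy-3,8-bis(triethylsilyloxy)cembr-15(17)-en-16-al | C[C@@]12O[C@H]1CC[C@@](C)(O[Si](CC)(CC)CC)[C@@H]3CC[C@@](C)(O3)[C@H](O[Si](CC)(CC)CC)C[C@@H](CC2)C(C=O)=C | intermediate
26 | (1R,3R,4R,7S,8R,11S,12S)-4,7:11,12-diepoxy-3,8-bis(triethylsilyloxy)cembr-15(17)-en-16-oic acid | C[C@@]12O[C@H]1CC[C@@](C)(O[Si](CC)(CC)CC)[C@@H]3CC[C@@](C)(O3)[C@H](O[Si](CC)(CC)CC)C[C@@H](CC2)C(=C)C(O)=O | intermediate
27 | (1R,3R,4R,7S,8R,11S,12R)-4,7-epoxy-11-hydroxy-3,8-bis(triethylsilyloxy)cembr-15(17)-en-16,12-olide | C=C1C(=O)O[C@]2(C)CC[C@@H]1C[C@@H](O[Si](CC)(CC)CC)[C@@]1(C)CC[C@H](O1)[C@](C)(O[Si](CC)(CC)CC)CC[C@@H]2O | intermediate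
28 | (1R,3R,4R,7S,8R,11S,12R)-4,7-epoxy-3,8,11-trihydroxycembr-15(17)-en-16,12-olide | C=C1C(=O)O[C@]2(C)CC[C@@H]1C[C@@H](O)[C@@]1(C)CC[C@H](O1)[C@](C)(O)CC[C@@H]2O | intermediate
29 | (1R,3R,4R,7S,8R,11S,12R)-3,11-diacetoxy-4,7-epoxy-8-hydroxycembr-15(17)-en-16,12-olide (CNP0343714.4) | C=C1C(=O)O[C@]2(C)CC[C@@H]1C[C@@H](OC(C)=O)[C@@]1(C)CC[C@H](O1)[C@](C)(O)CC[C@@H]2OC(C)=O | target

## Step count and risks

Total steps: 19. Longest linear sequence: 17 steps (4 → 29 through steps 3–19); the limonene branch (steps 1–2) joins at step 6.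

Most likely to fail, step 15 (face of the epoxidation): the sense of macrocyclic control cannot be predicted with confidence, and the wrong face would give the C11/C12 diastereomer of the lactone. The fallback sets out from 22. NBS in THF/H2O gives the anti bromohydrin (1R,3R,4R,7S,8R,11R,12S)-11-bromo-4,7-epoxy-3,8-bis(triethylsilyloxy)cembr-15(17)-en-12-ol F3 by attack of the electrophile on the same face a peracid uses. K2CO3 in MeOH then closes the C12 alkoxide onto C11 with inversion, so the epoxide oxygen ends on the opposite face, and the sequence comes back at 23.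

Second, step 14 (together with the ring closure of step 13 that feeds it): the macrocyclisation may be slow and the retro-ene step may not give only the (E)-alkene inside the ring. The fallback sets out from 17. KOH in MeOH/H2O cleaves the enol triflate at sulfur to the methyl ketone (1R,3R,4R,7S,8R)-4,7-epoxy-3,8,11-tris(triethylsilyloxy)-11,12-secocembr-15(17)-en-12-one F1. Swern oxidation of its primary silyl ether as in step 12 gives the keto aldehyde (1R,3R,4R,7S,8R)-4,7-epoxy-12-oxo-3,8-bis(triethylsilyloxy)-11,12-secocembr-15(17)-en-11-al F2. McMurry coupling (TiCl3(DME)1.5, Zn–Cu couple, DME, reflux, slow addition) then closes the ring and forms the trisubstituted alkene in one operation, with the (E)-isomer expected to predominate in a 14-membered ring, and returns to the route at 22.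

Third, step 16 (allylic oxidation next to an acid-sensitive epoxide): selenium-based oxidation of isopropenyl groups is often low-yielding and the selenous acid formed may open the 11,12-epoxide. The fallback sets out from 23. Ene-type chlorination with NaOCl and CeCl3·7H2O in CH2Cl2/H2O gives the allylic chloride (1R,3R,4R,7S,8R,11S,12S)-16-chloro-4,7:11,12-diepoxy-3,8-bis(triethylsilyloxy)cembr-15(17)-ene F4. Ganem oxidation (Me3NO, DMSO, 23 °C) converts it to the enal, coming back to the route at 25, which is carried to 26 under the step 17 conditions.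

## Further compounds

F1 | step 14 | (1R,3R,4R,7S,8R)-4,7-epoxy-3,8,11-tris(triethylsilyloxy)-11,12-secocembr-15(17)-en-12-one | CC[Si](CC)(CC)OCCC[C@@](C)(O[Si](CC)(CC)CC)[C@@H]1CC[C@@](C)(O1)[C@H](O[Si](CC)(CC)CC)C[C@@H](CCC(C)=O)C(C)=C
F2 | step 14 | (1R,3R,4R,7S,8R)-4,7-epoxy-12-oxo-3,8-bis(triethylsilyloxy)-11,12-secocembr-15(17)-en-11-al | O=CCC[C@@](C)(O[Si](CC)(CC)CC)[C@@H]1CC[C@@](C)(O1)[C@H](O[Si](CC)(CC)CC)C[C@@H](CCC(C)=O)C(C)=C
F3 | step 15 | (1R,3R,4R,7S,8R,11R,12S)-11-bromo-4,7-epoxy-3,8-bis(triethylsilyloxy)cembr-15(17)-en-12-ol | C[C@@]1(O)[C@H](Br)CC[C@@](C)(O[Si](CC)(CC)CC)[C@@H]2CC[C@@](C)(O2)[C@H](O[Si](CC)(CC)CC)C[C@@H](CC1)C(C)=C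
F4 | step 16 | (1R,3R,4R,7S,8R,11S,12S)-16-chloro-4,7:11,12-diepoxy-3,8-bis(triethylsilyloxy)cembr-15(17)-ene | C[C@@]12O[C@H]1CC[C@@](C)(O[Si](CC)(CC)CC)[C@@H]3CC[C@@](C)(O3)[C@H](O[Si](CC)(CC)CC)C[C@@H](CC2)C(CCl)=C
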